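**The leftover.** The reagent that starting material leaves behind is what can still feed the second intermediate, so count it first.

the same everywhere: partner 0.0469 M; reagent 0.0804 M; protic impurity 0.0134 M

| charge | starting material | capture agent | remark | time |
|---|---|---|---|---|
| dusk | 0.018 M | 0.067 M | run made earlier |  |
| winter | 0.072 M | 0.067 M | run made earlier |  |
| maple | 0.020 M | 0.0670 M |  | 2.5 min |
| elm | 0.030 M | 0.0670 M |  | 2.5 min |
| ash | 0.040 M | 0.0670 M |  | 2.5 min |
| alder | 0.060 M | 0.0670 M |  | 2.5 min |
| larch | 0.10 M | 0.0670 M |  | 2.5 min |

| run | time / s | target / % |
|---|---|---|
| dusk | 12.0 | 1.9 |
| dusk | 40.0 | 8.8 |
| dusk | 60.0 | 11.4 |
| dusk | 120 | 17.3 |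
| winter | 12.0 | 0.7 |
| winter | 40.0 | 6.6 |
| winter | 60.0 | 6.5 |
| winter | 120 | 6.7 |

(standard deviation of a reading: 1 percentage point)

- a species is counted by the starting material in it: one idle adduct counts as two
- amounts and yields of target count idle adduct too
- the numbers in the tables scatter by 1 percentage point (one standard deviation)
- on the list of suspects stand: starting material + protic impurity -> quenched substrate; starting material + target <-> idle adduct; starting material + reagent -> open intermediate; open intermediate + second intermediate -> target; reagent + partner -> second intermediate; second intermediate + capture agent -> trapped intermediate; 2 second intermediate -> homo product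
- in an amount of target, one idle adduct counts as one target
- the concentration of target that is asked is that of its free form alone
- "hardly changes" means that all values lie within two and a half points (for a concentration: within two and a half percent of the largest)

* [target] (only what is free in solution) at the end for maple, elm, ash, alder, larch, in this order
* how the row runs (rises, then falls / rises all the way / falls all the way / falls, then rises / hardly changes)

**Starting rates.** Between 12.0 s and 40.0 s, dusk makes target at 4.44 × 10⁻⁵ M/s and winter at 1.52 × 10⁻⁴ M/s, a reading of 3.42 times. Target needs open intermediate and second intermediate, so take its rate as proportional to open intermediate times leftover. As my own rough assumption, let protic impurity take its full charge of starting material. The rest takes reagent, which gives winter 0.0586 M open and 0.0218 M leftover, and dusk 0.00460 M open and 0.0758 M leftover. My product ratio is 3.66, close to the reading given its scatter.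

**What slows it.** Second intermediate is made from reagent and partner. On my reckoning, starting material cuts the reagent for that step by a factor of 3.69 in winter and 1.06 in dusk, and partner then draws on the leftover. As read from the scattered table, dusk's rate falls by a factor of 2.32 after 40.0 s. Winter reads 6.6% at 40.0 s and 6.7% at 120 s, flat within the scatter. So I expect the end amount to follow the same product.

**Balance charge.** On that assumption, open intermediate plus leftover equals the reagent charge, so their product peaks at an even split. That gives the balance charge, 0.0536 M, which is the impurity charge plus half the reagent charge. My row therefore rises, then falls, and turns between ash and alder.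

**The forecast.** The forecast reads 0.0037 M, 0.005 M, 0.0058 M, 0.0055 M, 0.0018 M, rises, then falls, on the ground that “Flux falls with charge while share rises”.

    starting material + protic impurity → quenched substrate (k = 12.0 /M/s)
    starting material + target ⇌ idle adduct, settled at all times (K = 38.0 /M)
    starting material + reagent → open intermediate (k = 1.90 /M/s)
    open intermediate + second intermediate → target (k = 0.560 /M/s)
    reagent + partner → second intermediate (k = 0.390 /M/s)
    second intermediate + capture agent → trapped intermediate (k = 0.970 /M/s)
    2 second intermediate → homo product (k = 0.250 /M/s)

**The flask.** The row is 0.00372 M, 0.00546 M, 0.00683 M, 0.00734 M, 0.00247 M: it rises, then falls, turning at 0.053 M against the balance charge of 0.0536 M. In maple at 0.430 min, starting material has a half-life of 0.13 min by its step with reagent, while reagent has 1.1 min by its step with partner, 9.06 times longer. Larch's charge stands 0.0464 M above the balance charge, which puts its reckoned leftover 0.00620 M below zero, and at 2.50 min larch's limiting reagent, reagent, is down to 0.0256% of its charge, with starting material at 17.3% of its charge.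

The runs come from a simulation on assumed constants, noise included.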